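**Retrosynthetic overview**
1. The target is cut back to a cis-2-aryl-1,4-benzodioxane-7-carbaldehyde: the (E)-3-hydroxypropenyl chain on C7 comes from the formyl group (Wittig reaction, hydride reduction), and the three hydroxyl groups are unmasked last.
2. Key disconnection: the two ring A C–O bonds of the dioxane. O1 is carried by the benzylic carbon C2, while O4 sits on C4a, which is para to C7 of ring A (the fused benzene); with C7 as CHO, a fluoride on C4a can be displaced by the C3 oxygen once the ring A phenoxide (the future O1) has opened a trans epoxide at C2.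
3. Building blocks: 4-fluoro-3-hydroxy-5-methoxybenzaldehyde (from 4-fluoro-3-methoxybenzaldehyde by acetalisation, C–H borylation next to fluorine and oxidation) and a (2R,3R)-3-aryl-2,3-epoxypropyl silyl ether (from 5-hydroxyvanillin by allylation, Horner–Wadsworth–Emmons olefination, reduction, Sharpless epoxidation and silylation).
4. Ring order: rings A and B are bought as the two benzaldehydes; the dioxane ring is the only ring formed, in the key step, where inversion at C2 and retention at C3 turn the trans epoxide into the cis (2S,3R) ring.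

Key step: step 9

Remark on locants: the benzodioxane is numbered O1, C2 (bears ring B), C3 (bears CH2O), O4, C4a, C5 (OMe), C6, C7 (side chain), C8, C8a throughout; ring A is the fused benzene and ring B the pendant aryl ring.
Remark on protecting groups: the ring B catechol is carried as a bis(allyl) ether and the primary alcohol as a triisopropylsilyl ether. The final unmasking then runs under near-neutral palladium catalysis, which should spare the acid-sensitive cinnamyl alcohol and the cis benzylic aryl ether (liable to epimerise once the para-phenol is free). The bulky silyl group should also resist migration to the neighbouring alkoxide formed in the key step.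

**Route**

Step 1
Reactants: 1 4-fluoro-3-methoxybenzaldehyde
Product: 2 2-(4-fluoro-3-methoxyphenyl)-1,3-dioxolane
Conditions: ethylene glycol, p-TsOH (cat.), toluene, reflux (Dean–Stark)
Reagents that add atoms: ethylene glycol, OCCO
Why: Acid-catalysed acetalisation with azeotropic removal of water masks the formyl group, which would otherwise be attacked by the boron hydride formed in step 2 and by the peroxide of step 3.

Step 2
Reactants: 2 2-(4-fluoro-3-methoxyphenyl)-1,3-dioxolane
Product: 3 2-[5-(1,3-dioxolan-2-yl)-2-fluoro-3-methoxyphenyl]-4,4,5,5-tetramethyl-1,3,2-dioxaborolane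
Conditions: B2pin2, [Ir(OMe)(cod)]2 (cat.), dtbpy (cat.), THF, 80 °C
Reagents that add atoms: bis(pinacolato)diboron, CC1(C)OB(OC1(C)C)B1OC(C)(C)C(C)(C)O1
Why: Iridium-catalysed aromatic C–H borylation is sterically governed, so the catalyst formed from [Ir(OMe)(cod)]2 and dtbpy should functionalise only the ring hydrogen whose sole neighbour is the small, C–H-acidifying fluorine, the other two being shielded by the methoxy and dioxolanyl groups.

Step 3
Reactants: 3 2-[5-(1,3-dioxolan-2-yl)-2-fluoro-3-methoxyphenyl]-4,4,5,5-tetramethyl-1,3,2-dioxaborolane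
Product: 5 4-fluoro-3-hydroxy-5-methoxybenzaldehyde, via phenol acetal 4 (not isolated)
Conditions: H2O2, NaOH, THF–H2O, 0 °C → rt; Na2S2O3; then 2 M HCl, rt
Reagents that add atoms: hydrogen peroxide, OO; water, O
Why: Boronate oxidation (hydroperoxide adds to boron and the aryl group migrates from boron to oxygen) puts the hydroxyl on the borylated carbon, and the aqueous acid then hydrolyses the dioxolane back to the aldehyde.

Step 4
Reactants: 6 5-hydroxyvanillin (3,4-dihydroxy-5-methoxybenzaldehyde)
Product: 7 3,4-bis(allyloxy)-5-methoxybenzaldehyde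
Conditions: allyl bromide, K2CO3, DMF, 50 °C (N2)
Reagents that add atoms: allyl bromide, C=CCBr
Why: Williamson etherification of both phenoxides gives a catechol protection that is stable to base, hydride, peroxide and fluoride and can be removed at the end under near-neutral palladium catalysis.

Step 5
Reactants: 7 3,4-bis(allyloxy)-5-methoxybenzaldehyde; 8 triethyl phosphonoacetate
Product: 9 ethyl (2E)-3-[3,4-bis(allyloxy)-5-methoxyphenyl]prop-2-enoate
Conditions: NaH, THF, 0 °C → rt; aq NH4Cl
Reagents that add atoms: triethyl phosphonoacetate (compound 8), CCOC(=O)CP(=O)(OCC)OCC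
Why: Horner–Wadsworth–Emmons olefination with the stabilised phosphonate anion should give the (E)-cinnamate through the thermodynamically favoured elimination pathway.

Step 6
Reactants: 9 ethyl (2E)-3-[3,4-bis(allyloxy)-5-methoxyphenyl]prop-2-enoate
Product: 10 (2E)-3-[3,4-bis(allyloxy)-5-methoxyphenyl]prop-2-en-1-ol
Conditions: iBu2AlH, CH2Cl2, −78 → 0 °C; aq potassium sodium tartrate
Reagents that add atoms: none
Why: iBu2AlH reduces the conjugated ester by 1,2-hydride delivery to the allylic alcohol without touching the alkene or the allyl ethers.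

Step 7
Reactants: 10 (2E)-3-[3,4-bis(allyloxy)-5-methoxyphenyl]prop-2-en-1-ol
Product: 11 [(2R,3R)-3-[3,4-bis(allyloxy)-5-methoxyphenyl]oxiran-2-yl]methanol
Conditions: Ti(OiPr)4 (cat.), D-(−)-diisopropyl tartrate (cat.), tBuOOH, 4 Å molecular sieves, CH2Cl2, −20 °C; NaOH–brine work-up
Reagents that add atoms: tert-butyl hydroperoxide, CC(C)(C)OO
Why: Sharpless asymmetric epoxidation: the catalyst formed from Ti(OiPr)4 and the tartrate binds the allylic hydroxyl and delivers the peroxide oxygen to one alkene face, the D-(−)-tartrate giving the (2R,3R) trans epoxy alcohol (mirror image of the (2S,3S) series that L-(+)-tartrates give with (E)-cinnamyl alcohols), while the isolated allyl ether alkenes are not epoxidised.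

Step 8
Reactants: 11 [(2R,3R)-3-[3,4-bis(allyloxy)-5-methoxyphenyl]oxiran-2-yl]methanol
Product: 12 {[(2R,3R)-3-[3,4-bis(allyloxy)-5-methoxyphenyl]oxiran-2-yl]methoxy}tri(propan-2-yl)silane
Conditions: iPr3SiCl, imidazole, DMF, 0 °C → rt
Reagents that add atoms: chlorotri(propan-2-yl)silane, CC(C)[Si](Cl)(C(C)C)C(C)C
Why: Silylation of the primary alcohol under mildly basic conditions blocks the Payne rearrangement and attack by a primary alkoxide in step 9, the bulky triisopropylsilyl group being chosen because it resists oxygen-to-oxygen migration.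

Step 9
Reactants: 5 4-fluoro-3-hydroxy-5-methoxybenzaldehyde; 12 {[(2R,3R)-3-[3,4-bis(allyloxy)-5-methoxyphenyl]oxiran-2-yl]methoxy}tri(propan-2-yl)silane
Product: 14 (2S,3R)-2-[3,4-bis(allyloxy)-5-methoxyphenyl]-5-methoxy-3-{[tri(propan-2-yl)silyl]oxymethyl}-2,3-dihydro-1,4-benzodioxine-7-carbaldehyde, via erythro fluoro alkoxide 13 (not isolated)
Conditions: Cs2CO3, DMF, 90 °C (argon)
Reagents that add atoms: none
Why: Cs2CO3 forms the phenoxide of 5, which opens the trans epoxide of 12 by SN2 attack at the benzylic carbon (O1–C2, inversion) to give the erythro caesium alkoxide 13; its C3 oxygen, now held next to the fluorine, adds to C4a to give a Meisenheimer complex stabilised by the para formyl group, and fluoride is expelled (O4–C4a). The closest known reaction type is the tandem epoxide opening and intramolecular SNAr etherification of ortho-halophenols that gives 1,4-benzodioxanes. The dioxane ring closes in a 6-exo mode by attack of the alkoxide on the arene carbon. The C2 stereocentre is fixed by the stereospecific backside opening of the (2R,3R) epoxide set in step 7, and C3 keeps its oxygen and its configuration, so one inversion and one retention convert the trans epoxide into the cis (2S,3R) ring. The step needs benzylic regioselectivity in the opening, which the electron-rich ring B and the hindered, inductively deactivated carbon bearing CH2OSi(iPr)3 should secure, and SNAr at C4a only, which is the one ring A carbon activated by the para formyl group; the non-migrating silyl group and the base-stable allyl ethers keep the alkoxide on C3.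

Step 10
Reactants: 14 (2S,3R)-2-[3,4-bis(allyloxy)-5-methoxyphenyl]-5-methoxy-3-{[tri(propan-2-yl)silyl]oxymethyl}-2,3-dihydro-1,4-benzodioxine-7-carbaldehyde; 15 ethyl (triphenylphosphoranylidene)acetate
Product: 16 ethyl (2E)-3-[(2S,3R)-2-[3,4-bis(allyloxy)-5-methoxyphenyl]-5-methoxy-3-{[tri(propan-2-yl)silyl]oxymethyl}-2,3-dihydro-1,4-benzodioxin-7-yl]prop-2-enoate
Conditions: Ph3P=CHCO2Et, toluene, 80 °C
Reagents that add atoms: ethyl (triphenylphosphoranylidene)acetate (compound 15), CCOC(=O)C=P(c1ccccc1)(c1ccccc1)c1ccccc1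
Why: Wittig olefination with the stabilised ylide should give the (E)-enoate under neutral conditions that leave the cis dioxane stereocentres untouched.

Step 11
Reactants: 16 ethyl (2E)-3-[(2S,3R)-2-[3,4-bis(allyloxy)-5-methoxyphenyl]-5-methoxy-3-{[tri(propan-2-yl)silyl]oxymethyl}-2,3-dihydro-1,4-benzodioxin-7-yl]prop-2-enoate
Product: 17 (2E)-3-[(2S,3R)-2-[3,4-bis(allyloxy)-5-methoxyphenyl]-5-methoxy-3-{[tri(propan-2-yl)silyl]oxymethyl}-2,3-dihydro-1,4-benzodioxin-7-yl]prop-2-en-1-ol
Conditions: iBu2AlH, CH2Cl2, −78 °C; aq potassium sodium tartrate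
Reagents that add atoms: none
Why: 1,2-Reduction of the enoate by iBu2AlH gives the (E)-allylic alcohol, the silyl ether, allyl ethers and benzodioxane being inert to the hydride.

Step 12
Reactants: 17 (2E)-3-[(2S,3R)-2-[3,4-bis(allyloxy)-5-methoxyphenyl]-5-methoxy-3-{[tri(propan-2-yl)silyl]oxymethyl}-2,3-dihydro-1,4-benzodioxin-7-yl]prop-2-en-1-ol
Product: 18 (2E)-3-[(2S,3R)-2-[3,4-bis(allyloxy)-5-methoxyphenyl]-3-(hydroxymethyl)-5-methoxy-2,3-dihydro-1,4-benzodioxin-7-yl]prop-2-en-1-ol
Conditions: Bu4NF, THF, 0 °C → rt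
Reagents that add atoms: none
Why: Fluoride cleaves the Si–O bond while both phenols are still allyl-protected, so no phenoxide that could open the benzylic ether through a quinone methide is present under the basic conditions.

Step 13
Reactants: 18 (2E)-3-[(2S,3R)-2-[3,4-bis(allyloxy)-5-methoxyphenyl]-3-(hydroxymethyl)-5-methoxy-2,3-dihydro-1,4-benzodioxin-7-yl]prop-2-en-1-ol
Product: 19 CNP0174261.1, 5-[(2S,3R)-3-(hydroxymethyl)-7-[(1E)-3-hydroxyprop-1-en-1-yl]-5-methoxy-2,3-dihydro-1,4-benzodioxin-2-yl]-3-methoxybenzene-1,2-diol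
Conditions: Pd(PPh3)4 (cat.), morpholine, THF, rt (degassed)
Reagents that add atoms: none
Why: Tsuji–Trost-type deallylation: zerovalent palladium ionises the aryl allyl ethers to π-allyl complexes and phenoxides, and morpholine traps the allyl fragment, conditions that should leave the unactivated allylic alcohol, the (E)-alkene and the cis stereocentres alone.

**Compound list**
1 | 4-fluoro-3-methoxybenzaldehyde | COc1cc(C=O)ccc1F | starting material
2 | 2-(4-fluoro-3-methoxyphenyl)-1,3-dioxolane | COc1cc(C2OCCO2)ccc1F | intermediate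
3 | 2-[5-(1,3-dioxolan-2-yl)-2-fluoro-3-methoxyphenyl]-4,4,5,5-tetramethyl-1,3,2-dioxaborolane | COc1cc(C2OCCO2)cc(B3OC(C)(C)C(C)(C)O3)c1F | intermediate
4 | 5-(1,3-dioxolan-2-yl)-2-fluoro-3-methoxyphenol (phenol acetal) | COc1cc(C2OCCO2)cc(O)c1F | intermediate
5 | 4-fluoro-3-hydroxy-5-methoxybenzaldehyde | O=Cc1cc(O)c(F)c(OC)c1 | intermediate
6 | 5-hydroxyvanillin (3,4-dihydroxy-5-methoxybenzaldehyde) | O=Cc1cc(O)c(O)c(OC)c1 | starting material
7 | 3,4-bis(allyloxy)-5-methoxybenzaldehyde | COc1cc(C=O)cc(OCC=C)c1OCC=C | intermediate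
8 | triethyl phosphonoacetate | CCOC(=O)CP(=O)(OCC)OCC | starting material
9 | ethyl (2E)-3-[3,4-bis(allyloxy)-5-methoxyphenyl]prop-2-enoate | COc1cc(/C=C/C(=O)OCC)cc(OCC=C)c1OCC=C | intermediate
10 | (2E)-3-[3,4-bis(allyloxy)-5-methoxyphenyl]prop-2-en-1-ol | COc1cc(/C=C/CO)cc(OCC=C)c1OCC=C | intermediate
11 | [(2R,3R)-3-[3,4-bis(allyloxy)-5-methoxyphenyl]oxiran-2-yl]methanol | COc1cc([C@H]2O[C@@H]2CO)cc(OCC=C)c1OCC=C | intermediate
12 | {[(2R,3R)-3-[3,4-bis(allyloxy)-5-methoxyphenyl]oxiran-2-yl]methoxy}tri(propan-2-yl)silane | COc1cc([C@H]2O[C@@H]2CO[Si](C(C)C)(C(C)C)C(C)C)cc(OCC=C)c1OCC=C | intermediate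
13 | erythro fluoro alkoxide, drawn as the alcohol 3-{[(1S,2R)-1-[3,4-bis(allyloxy)-5-methoxyphenyl]-2-hydroxy-3-{[tri(propan-2-yl)silyl]oxy}propyl]oxy}-4-fluoro-5-methoxybenzaldehyde | COc1cc([C@H](Oc2cc(C=O)cc(OC)c2F)[C@H](O)CO[Si](C(C)C)(C(C)C)C(C)C)cc(OCC=C)c1OCC=C | intermediate
14 | (2S,3R)-2-[3,4-bis(allyloxy)-5-methoxyphenyl]-5-methoxy-3-{[tri(propan-2-yl)silyl]oxymethyl}-2,3-dihydro-1,4-benzodioxine-7-carbaldehyde | COc1cc([C@@H]2Oc3cc(C=O)cc(OC)c3O[C@@H]2CO[Si](C(C)C)(C(C)C)C(C)C)cc(OCC=C)c1OCC=C | intermediate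
15 | ethyl (triphenylphosphoranylidene)acetate | CCOC(=O)C=P(c1ccccc1)(c1ccccc1)c1ccccc1 | starting material
16 | ethyl (2E)-3-[(2S,3R)-2-[3,4-bis(allyloxy)-5-methoxyphenyl]-5-methoxy-3-{[tri(propan-2-yl)silyl]oxymethyl}-2,3-dihydro-1,4-benzodioxin-7-yl]prop-2-enoate | COc1cc([C@@H]2Oc3cc(/C=C/C(=O)OCC)cc(OC)c3O[C@@H]2CO[Si](C(C)C)(C(C)C)C(C)C)cc(OCC=C)c1OCC=C | intermediate
17 | (2E)-3-[(2S,3R)-2-[3,4-bis(allyloxy)-5-methoxyphenyl]-5-methoxy-3-{[tri(propan-2-yl)silyl]oxymethyl}-2,3-dihydro-1,4-benzodioxin-7-yl]prop-2-en-1-ol | COc1cc([C@@H]2Oc3cc(/C=C/CO)cc(OC)c3O[C@@H]2CO[Si](C(C)C)(C(C)C)C(C)C)cc(OCC=C)c1OCC=C | intermediate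
18 | (2E)-3-[(2S,3R)-2-[3,4-bis(allyloxy)-5-methoxyphenyl]-3-(hydroxymethyl)-5-methoxy-2,3-dihydro-1,4-benzodioxin-7-yl]prop-2-en-1-ol | COc1cc([C@@H]2Oc3cc(/C=C/CO)cc(OC)c3O[C@@H]2CO)cc(OCC=C)c1OCC=C | intermediate
19 | CNP0174261.1, 5-[(2S,3R)-3-(hydroxymethyl)-7-[(1E)-3-hydroxyprop-1-en-1-yl]-5-methoxy-2,3-dihydro-1,4-benzodioxin-2-yl]-3-methoxybenzene-1,2-diol | COc1cc([C@@H]2Oc3cc(/C=C/CO)cc(OC)c3O[C@@H]2CO)cc(O)c1O | target

**Step count and risks**
Total steps: 13 (steps 1–3 make the fluorophenol, steps 4–8 the epoxide, steps 9–13 the union and endgame).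
Longest linear sequence: 10 steps (5-hydroxyvanillin 6 to target 19, steps 4–13).

Steps most likely to fail:

1. Step 9 (key cascade). The phenoxide may open the epoxide partly at the non-benzylic carbon, or the SNAr closure onto a fluoroarene flanked by two oxygen substituents may lag behind silyl transfer and intermolecular etherification. The two C–O bonds would then be made in separate, individually controlled operations setting out from 11 and 5. Heating the unprotected epoxy alcohol 11 with 5 and NaOH (about one equivalent) in water–tert-butanol at 60 °C, conditions under which phenoxides are known to open free trans-3-arylglycidols at the benzylic carbon with inversion, should give the erythro diol 3-{[(1S,2R)-1-[3,4-bis(allyloxy)-5-methoxyphenyl]-2,3-dihydroxypropyl]oxy}-4-fluoro-5-methoxybenzaldehyde F1. Selective silylation of its primary hydroxyl (iPr3SiCl, imidazole, CH2Cl2, 0 °C) would give 13 as an isolated alcohol, and KOtBu in THF (0 °C → rt) would close the dioxane ring by SNAr, returning to the route at 14.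

2. Step 7 (Sharpless epoxidation). The Lewis-acidic titanium medium or the work-up may open the electron-rich benzylic epoxide, or facial selectivity may be eroded. The order of silylation and epoxidation would then be reversed and the oxidant changed, setting out from 10. Silylation (iPr3SiCl, imidazole, DMF) should give the cinnamyl ether (E)-{[3-[3,4-bis(allyloxy)-5-methoxyphenyl]prop-2-en-1-yl]oxy}tri(propan-2-yl)silane F2. Shi epoxidation with the D-fructose-derived ketone catalyst (KHSO5 as 2KHSO5·KHSO4·K2SO4, K2CO3, MeCN–dimethoxymethane–aqueous buffer, 0 °C) works at basic pH, is known to give (R,R) epoxides from (E)-cinnamyl ethers and should react far more slowly with the monosubstituted allyl ether alkenes; it should give 12 directly, where the route is rejoined.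

3. Step 13 (final deallylation). Pd(PPh3)4 may ionise the electron-rich cinnamyl alcohol (allyl scrambling or amination), and the freed catechol must be handled without air or base. The catechol would then be unmasked before the allylic alcohol exists, setting out from 16. Pd(PPh3)4 and morpholine in THF should give the catechol ester ethyl (2E)-3-[(2S,3R)-2-(3,4-dihydroxy-5-methoxyphenyl)-5-methoxy-3-{[tri(propan-2-yl)silyl]oxymethyl}-2,3-dihydro-1,4-benzodioxin-7-yl]prop-2-enoate F3. Excess iBu2AlH (THF, −78 → 0 °C, the phenols being carried as aluminium phenoxides) should reduce it to (2E)-3-[(2S,3R)-2-(3,4-dihydroxy-5-methoxyphenyl)-5-methoxy-3-{[tri(propan-2-yl)silyl]oxymethyl}-2,3-dihydro-1,4-benzodioxin-7-yl]prop-2-en-1-ol F4. Desilylation with Bu4NF buffered by AcOH (THF, rt), which avoids free phenoxide, should then give 19.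

**Further compounds**
F1 | step 9 | 3-{[(1S,2R)-1-[3,4-bis(allyloxy)-5-methoxyphenyl]-2,3-dihydroxypropyl]oxy}-4-fluoro-5-methoxybenzaldehyde | COc1cc([C@H](Oc2cc(C=O)cc(OC)c2F)[C@H](O)CO)cc(OCC=C)c1OCC=C
F2 | step 7 | (E)-{[3-[3,4-bis(allyloxy)-5-methoxyphenyl]prop-2-en-1-yl]oxy}tri(propan-2-yl)silane | COc1cc(/C=C/CO[Si](C(C)C)(C(C)C)C(C)C)cc(OCC=C)c1OCC=C
F3 | step 13 | ethyl (2E)-3-[(2S,3R)-2-(3,4-dihydroxy-5-methoxyphenyl)-5-methoxy-3-{[tri(propan-2-yl)silyl]oxymethyl}-2,3-dihydro-1,4-benzodioxin-7-yl]prop-2-enoate | COc1cc([C@@H]2Oc3cc(/C=C/C(=O)OCC)cc(OC)c3O[C@@H]2CO[Si](C(C)C)(C(C)C)C(C)C)cc(O)c1O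
F4 | step 13 | (2E)-3-[(2S,3R)-2-(3,4-dihydroxy-5-methoxyphenyl)-5-methoxy-3-{[tri(propan-2-yl)silyl]oxymethyl}-2,3-dihydro-1,4-benzodioxin-7-yl]prop-2-en-1-ol | COc1cc([C@@H]2Oc3cc(/C=C/CO)cc(OC)c3O[C@@H]2CO[Si](C(C)C)(C(C)C)C(C)C)cc(O)c1O
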